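**Retrosynthetic overview**

1. Atom labels follow caryophyllane numbering (C1–C11; C1'–C4' are the four dioxine carbons). The plan rests on ring bond C6–C7 of the nine-membered ring (C1–C9): C6 is allylic to C4=C5 (the later oxirane) and C7 is α to the C8 ketone (the later C8=CH2), so this bond is closed by allyl-palladium alkylation of a β-keto ester.
2. Target ⇒ C4–C5 epoxidation last; 1,2-dioxin-3-ol ⇒ Z-enone carrying an (S)-epoxide plus H2O2; C11–C1' side chain ⇒ C11 aldehyde plus an alkynyl epoxide.
3. Cyclobutane ⇒ Wolff contraction of a 2-diazocyclopentanone; C1–C2 ⇒ conjugate addition of the complete E-allyl arm to a 4,4-disubstituted cyclopentenone; C11 ⇒ asymmetric methyl conjugate addition.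
4. Ring order: cyclopentenone (temporary) → cyclobutane → nine-membered carbocycle → 1,2-dioxine → oxirane.

Key step: step 14

Remark: C1' is a hemiperketal centre that equilibrates through the open hydroperoxy enone, and the anomer of the target (axial OH, equatorial cyclobutyl) is taken to be the thermodynamic one; the ligand enantiomer in step 6 is the one that gives (R)-10.

**Route**

Step 1
Reactants: 1 4-bromobut-1-yne
Product: 3 methyl (E)-5-bromo-3-methylpent-2-enoate, via alkenylalane 2 (not isolated)
Conditions: Me3Al, Cp2ZrCl2 (cat.), CH2Cl2, 0 °C → rt; then ClCO2Me, 0 °C → rt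
Reagents that add atoms: trimethylaluminium C[Al](C)C; methyl chloroformate COC(=O)Cl
Why: Negishi zirconium-catalysed carboalumination adds Me–Al syn across the terminal alkyne (methyl to the internal carbon) and the neutral alkenylalane, which does not attack the primary bromide, is acylated by the chloroformate with retention, fixing the E trisubstituted alkene.

Step 2
Reactants: 3 methyl (E)-5-bromo-3-methylpent-2-enoate
Product: 4 (E)-5-bromo-3-methylpent-2-en-1-ol
Conditions: DIBAL-H, CH2Cl2, −78 °C; Rochelle salt work-up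
Reagents that add atoms: none
Why: DIBAL-H 1,2-reduction of the enoate gives the allylic alcohol and should leave the primary bromide and the alkene geometry untouched at low temperature.

Step 3
Reactants: 4 (E)-5-bromo-3-methylpent-2-en-1-ol
Product: 5 (E)-[(5-bromo-3-methylpent-2-en-1-yl)oxy](tert-butyl)dimethylsilane
Conditions: TBSCl, imidazole, CH2Cl2, 0 °C → rt
Reagents that add atoms: tert-butyldimethylsilyl chloride CC(C)(C)[Si](C)(C)Cl
Why: Standard silylation of a primary allylic alcohol gives an ether that tolerates Grignard formation and enolate chemistry.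

Step 4
Reactants: 6 2,2-dimethoxyacetaldehyde; 7 methyl vinyl ketone
Product: 8 1,1-dimethoxyhexane-2,5-dione
Conditions: 3-benzyl-5-(2-hydroxyethyl)-4-methylthiazolium chloride (cat.), Et3N, EtOH, 75 °C
Reagents that add atoms: none
Why: Stetter reaction, in which the thiazolium-derived acyl anion equivalent of the aldehyde adds 1,4 to the vinyl ketone to give the 1,4-diketone.

Step 5
Reactants: 8 1,1-dimethoxyhexane-2,5-dione
Product: 9 3-(dimethoxymethyl)cyclopent-2-en-1-one
Conditions: aq. NaOH, EtOH, reflux
Reagents that add atoms: none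
Why: Intramolecular aldol condensation, in which only attack of the methyl-ketone enolate on the acetal-bearing ketone gives a five-membered ring that can dehydrate to a conjugated enone.

Step 6
Reactants: 9 3-(dimethoxymethyl)cyclopent-2-en-1-one
Product: 10 (R)-3-(dimethoxymethyl)-3-methylcyclopentan-1-one
Conditions: Me3Al, Cu(OTf)2 (cat.), chiral NHC (or phosphoramidite) ligand (cat.), THF, −30 °C; aqueous work-up
Reagents that add atoms: trimethylaluminium C[Al](C)C
Why: Copper-catalysed asymmetric conjugate addition of Me3Al to a β-substituted cyclopentenone builds the quaternary centre (future C11), with the face chosen by the chiral ligand.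

Step 7
Reactants: 10 (R)-3-(dimethoxymethyl)-3-methylcyclopentan-1-one
Product: 12 (S)-4-(dimethoxymethyl)-4-methylcyclopent-2-en-1-one, via silyl enol ether 11 (not isolated)
Conditions: LDA, TMSCl, THF, −78 °C; then Pd(OAc)2, MeCN, rt
Reagents that add atoms: none
Why: Saegusa–Ito oxidation, in which LDA removes a proton from the α-CH2 remote from the quaternary carbon and Pd(II) dehydrogenates that silyl enol ether, leaving the stereocentre untouched.

Step 8
Reactants: 5 (E)-[(5-bromo-3-methylpent-2-en-1-yl)oxy](tert-butyl)dimethylsilane; 12 (S)-4-(dimethoxymethyl)-4-methylcyclopent-2-en-1-one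
Product: 14 (3S,4S)-3-[(E)-5-(tert-butyldimethylsilyloxy)-3-methylpent-3-en-1-yl]-4-(dimethoxymethyl)-4-methyl-1-(trimethylsilyloxy)cyclopent-1-ene, via Grignard reagent 13 (not isolated)
Conditions: Mg, THF, 40 °C; then CuBr·SMe2 (cat.), TMSCl, HMPA, THF, −78 °C, add 12; Et3N, non-acidic work-up
Reagents that add atoms: chlorotrimethylsilane C[Si](C)(C)Cl
Why: TMSCl-accelerated copper-catalysed conjugate addition should deliver the arm to the β-carbon anti to the α-branched CH(OMe)2 group on the neighbouring quaternary carbon (sets C1, arm cis to methyl) and trap the enolate regiospecifically at the future C9.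

Step 9
Reactants: 14 the silyl enol ether from step 8
Product: 17 (3R,4S)-2-diazo-3-[(E)-5-(tert-butyldimethylsilyloxy)-3-methylpent-3-en-1-yl]-4-(dimethoxymethyl)-4-methylcyclopentan-1-one, via lithium enolate 15 (not isolated), via trifluoroacetyl ketone 16 (not isolated)
Conditions: MeLi, THF, 0 °C; CF3CO2CH2CF3, −78 °C; dilute HCl work-up; then MsN3, Et3N, H2O, MeCN, rt
Reagents that add atoms: methanesulfonyl azide CS(=O)(=O)N=[N+]=[N-]
Why: Regiospecific regeneration of the enolate from the silyl enol ether, Claisen-type trifluoroacetylation and detrifluoroacetylative diazo transfer place the diazo group at C9 only.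

Step 10
Reactants: 17 the α-diazoketone from step 9
Product: 20 methyl (1R,2S,3S)-2-[(E)-5-(tert-butyldimethylsilyloxy)-3-methylpent-3-en-1-yl]-3-(dimethoxymethyl)-3-methylcyclobutane-1-carboxylate, via ketene 18 (not isolated), via cis ester 19 (not isolated)
Conditions: hν (≥300 nm, Pyrex), MeOH, rt; then NaOMe (cat.), MeOH, 40 °C
Reagents that add atoms: methanol CO
Why: Photochemical Wolff rearrangement contracts the 2-diazocyclopentanone with migration of C10, methanol traps the ketene, and methoxide equilibrates the enolisable C9 to the more stable 1,2-trans ester (sets C9).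

Step 11
Reactants: 20 the trans cyclobutane ester from step 10
Product: 21 methyl 3-[(1R,2S,3S)-2-[(E)-5-(tert-butyldimethylsilyloxy)-3-methylpent-3-en-1-yl]-3-(dimethoxymethyl)-3-methylcyclobutyl]-3-oxopropanoate
Conditions: MeOAc, LDA, THF, −78 °C (excess enolate); add 20, −78 → −30 °C; AcOH quench
Reagents that add atoms: methyl acetate CC(=O)OC
Why: Crossed Claisen condensation with excess lithio methyl acetate, driven by deprotonation of the product β-keto ester, with silyl ether and acetal inert.

Step 12
Reactants: 21 the silyl-protected β-keto ester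
Product: 22 methyl 3-[(1R,2S,3S)-3-(dimethoxymethyl)-2-[(E)-5-hydroxy-3-methylpent-3-en-1-yl]-3-methylcyclobutyl]-3-oxopropanoate
Conditions: PPTS (cat.), MeOH, rt
Reagents that add atoms: none
Why: Mild acid methanolysis removes the primary allylic TBS ether, while the dimethyl acetal only exchanges with the solvent and the β-keto ester is stable.

Step 13
Reactants: 22 the allylic alcohol
Product: 23 methyl 3-[(1R,2S,3S)-3-(dimethoxymethyl)-2-[(E)-5-(methoxycarbonyloxy)-3-methylpent-3-en-1-yl]-3-methylcyclobutyl]-3-oxopropanoate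
Conditions: ClCO2Me, pyridine, CH2Cl2, 0 °C
Reagents that add atoms: methyl chloroformate COC(=O)Cl
Why: Acylation of the primary allylic alcohol gives the carbonate that lets the π-allyl complex form without added base.

Step 14
Reactants: 23 the E-allylic carbonate β-keto ester
Product: 24 methyl (1S,4E,9R,11S)-11-(dimethoxymethyl)-4,11-dimethyl-8-oxobicyclo[7.2.0]undec-4-ene-7-carboxylate (C7 epimers and enol)
Conditions: Pd2(dba)3·CHCl3 (5 mol %), dppe (12 mol %), THF, 65 °C, slow addition of 23 to a final 0.002 M
Reagents that add atoms: none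
Why: Pd(0) ionises the E-allylic carbonate with loss of CO2 to give the syn π-allyl complex over C4–C6 and methoxide, which deprotonates the β-keto ester at C7, and the soft enolate attacks the allyl face anti to palladium. The closest known reaction type is the palladium-catalysed intramolecular allylic alkylation of stabilised enolates under neutral carbonate conditions (Tsuji–Trost cyclisation), which closes medium and large rings at the less hindered allyl terminus. Attack at the primary terminus C6 forms C6–C7 and closes the nine-membered ring, endo with respect to the allyl unit, whereas attack at C4 would give a seven-membered ring with a vinyl-bearing quaternary carbon. No lasting stereocentre is formed: C7 is labile and is erased in step 15, and C1, C9 and C11 are carried over from 23, with C9 still able to settle to the trans fusion at the ketone stage. The step needs C6 rather than C4 attack and retention of the 4E geometry; the fully substituted C4 terminus and the trans-1,2 arms on the cyclobutane favour the first, and capture of the syn complex before π–σ–π isomerisation, helped by chloride-free conditions, a chelating phosphine and high dilution, must secure the second.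

Step 15
Reactants: 24 the bicyclic β-keto ester
Product: 25 (1S,4E,9R,11S)-11-(dimethoxymethyl)-4,11-dimethylbicyclo[7.2.0]undec-4-en-8-one
Conditions: LiCl, H2O, DMSO, 140 °C
Reagents that add atoms: none
Why: Krapcho dealkoxycarbonylation (chloride SN2 at the ester methyl, then loss of CO2) removes the C7 ester and its labile centre, and C9 can equilibrate to the more stable trans ring fusion under these conditions.

Step 16
Reactants: 25 the bicyclic ketone
Product: 26 (1S,4E,9R,11S)-11-(dimethoxymethyl)-4,11-dimethyl-8-methylenebicyclo[7.2.0]undec-4-ene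
Conditions: Ph3PCH3Br, KOtBu, THF, 0 → 50 °C
Reagents that add atoms: methyltriphenylphosphonium bromide [Br-].C[P+](c1ccccc1)(c1ccccc1)c1ccccc1
Why: Wittig methylenation of the C8 ketone, with any base-induced epimerisation at C9 running toward the trans-fused isomer.

Step 17
Reactants: 26 the diene acetal
Product: 27 (1S,4E,9R,11S)-4,11-dimethyl-8-methylenebicyclo[7.2.0]undec-4-ene-11-carbaldehyde
Conditions: PPTS (cat.), acetone/H2O 10:1, 50 °C
Reagents that add atoms: water O
Why: Mild acid-catalysed acetal hydrolysis unmasks the non-enolisable neopentyl aldehyde under conditions weak enough for the strained diene.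

Step 18
Reactants: 28 (S)-(2-methyloxiran-2-yl)methanol
Product: 30 (S)-2-ethynyl-2-methyloxirane, via epoxy aldehyde 29 (not isolated)
Conditions: Dess–Martin periodinane, pyridine, CH2Cl2, 0 °C; filtered solution, then dimethyl (1-diazo-2-oxopropyl)phosphonate, K2CO3, MeOH, 0 °C → rt; product kept as a solution (volatile)
Reagents that add atoms: dimethyl (1-diazo-2-oxopropyl)phosphonate CC(=O)C(=[N+]=[N-])P(=O)(OC)OC
Why: Dess–Martin oxidation followed by Ohira–Bestmann (Seyferth–Gilbert) homologation turns CH2OH into C≡CH without touching the quaternary epoxide carbon, so its configuration is retained.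

Step 19
Reactants: 27 the C11 aldehyde; 30 (S)-2-ethynyl-2-methyloxirane
Product: 32 1-[(1S,4E,9R,11S)-4,11-dimethyl-8-methylenebicyclo[7.2.0]undec-4-en-11-yl]-3-[(S)-2-methyloxiran-2-yl]prop-2-yn-1-ol (both carbinol epimers), via lithium acetylide 31 (not isolated)
Conditions: n-BuLi, THF, −78 °C; add 27, −78 → −30 °C; then H2O
Reagents that add atoms: none
Why: Addition of a lithium acetylide to a non-enolisable aldehyde; the new carbinol centre is oxidised away in the next step, so its configuration does not matter.

Step 20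
Reactants: 32 the propargylic alcohol
Product: 33 1-[(1S,4E,9R,11S)-4,11-dimethyl-8-methylenebicyclo[7.2.0]undec-4-en-11-yl]-3-[(S)-2-methyloxiran-2-yl]prop-2-yn-1-one
Conditions: Dess–Martin periodinane, pyridine, CH2Cl2, 0 °C → rt
Reagents that add atoms: none
Why: Dess–Martin oxidation of a propargylic alcohol to the ynone, with pyridine buffering the acid-labile epoxide.

Step 21
Reactants: 33 the ynone
Product: 34 (Z)-1-[(1S,4E,9R,11S)-4,11-dimethyl-8-methylenebicyclo[7.2.0]undec-4-en-11-yl]-3-[(S)-2-methyloxiran-2-yl]prop-2-en-1-one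
Conditions: H2 (1 atm), Lindlar catalyst, quinoline, EtOAc, 0 °C, stopped at one equivalent
Reagents that add atoms: none
Why: Lindlar semi-hydrogenation delivers H2 syn to the conjugated alkyne to give the Z-enone, and the poisoned catalyst should spare the isolated alkenes.

Step 22
Reactants: 34 the Z-epoxy enone
Product: 36 (3R,6R)-3-[(1S,4E,9R,11S)-4,11-dimethyl-8-methylenebicyclo[7.2.0]undec-4-en-11-yl]-6-(hydroxymethyl)-6-methyl-3,6-dihydro-1,2-dioxin-3-ol, via hydroperoxy hemiketal 35 (not isolated)
Conditions: anhydrous H2O2 in Et2O (excess), PPTS (cat.), Et2O/CH2Cl2, 0 °C → rt, dark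
Reagents that add atoms: hydrogen peroxide OO
Why: Proposed new method: H2O2 adds reversibly to the enone carbonyl to give hydroperoxy hemiketal 35, whose OOH group is held beside the epoxide by the Z alkene and opens the acid-activated tertiary allylic carbon C4' in a 6-exo SN2-type attack with inversion (S epoxide → R centre), releasing CH2OH and closing the 1,2-dioxine, after which C1' equilibrates through the open hydroperoxy enone to the drawn anomer; the closest known reaction types are the H2O2/epoxy-ketone cascade to 1,2-dioxolan-3-ols and 1,2-dioxan-3-ols and the acid-catalysed perhydrolysis of 2,2-disubstituted epoxides at the more substituted carbon.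

Step 23
Reactants: 36 the dioxinol primary alcohol
Product: 37 [(3R,6R)-6-[(1S,4E,9R,11S)-4,11-dimethyl-8-methylenebicyclo[7.2.0]undec-4-en-11-yl]-6-hydroxy-3-methyl-3,6-dihydro-1,2-dioxin-3-yl]methyl acetate
Conditions: Ac2O, pyridine, CH2Cl2, 0 °C
Reagents that add atoms: acetic anhydride CC(=O)OC(C)=O
Why: Selective acetylation of the primary alcohol, since the tertiary hemiperketal hydroxyl is too hindered, and capping the CH2OH also removes the competing hydroxy-hemiketal ring-chain tautomer.

Step 24
Reactants: 37 the dioxinol acetate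
Product: 38 CNP0169860.1 (target)
Conditions: mCPBA (1.05 equiv), Na2HPO4, CH2Cl2, −20 → 0 °C
Reagents that add atoms: meta-chloroperoxybenzoic acid OOC(=O)c1cccc(Cl)c1
Why: Prilezhaev epoxidation, in which the strained E-trisubstituted C4=C5 alkene should react far faster than the exocyclic and dioxine alkenes and be attacked on its exposed outer face, as in the caryophyllene to caryophyllene oxide conversion, giving the 4S,5S oxirane (sets C4 and C5).

**Compound list**

1 | 4-bromobut-1-yne | C#CCCBr | starting material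
2 | (E)-(4-bromo-2-methylbut-1-en-1-yl)dimethylalane | C[Al](C)/C=C(\C)CCBr | intermediate (not isolated)
3 | methyl (E)-5-bromo-3-methylpent-2-enoate | COC(=O)/C=C(\C)CCBr | intermediate
4 | (E)-5-bromo-3-methylpent-2-en-1-ol | OC/C=C(\C)CCBr | intermediate
5 | (E)-[(5-bromo-3-methylpent-2-en-1-yl)oxy](tert-butyl)dimethylsilane | CC(C)(C)[Si](C)(C)OC/C=C(\C)CCBr | intermediate
6 | 2,2-dimethoxyacetaldehyde | COC(OC)C=O | starting material
7 | methyl vinyl ketone (but-3-en-2-one) | CC(=O)C=C | starting material
8 | 1,1-dimethoxyhexane-2,5-dione | COC(OC)C(=O)CCC(C)=O | intermediate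
9 | 3-(dimethoxymethyl)cyclopent-2-en-1-one | COC(OC)C1=CC(=O)CC1 | intermediate
10 | (R)-3-(dimethoxymethyl)-3-methylcyclopentan-1-one | O=C1CC[C@@](C)(C(OC)OC)C1 | intermediate
11 | kinetic trimethylsilyl enol ether of 10 (double bond toward the CH2 remote from the quaternary carbon) | C[Si](C)(C)OC1=CC[C@@](C)(C(OC)OC)C1 | intermediate (not isolated)
12 | (S)-4-(dimethoxymethyl)-4-methylcyclopent-2-en-1-one | O=C1C=C[C@@](C)(C(OC)OC)C1 | intermediate
13 | (E)-[5-(tert-butyldimethylsilyloxy)-3-methylpent-3-en-1-yl]magnesium bromide | CC(C)(C)[Si](C)(C)OC/C=C(\C)CC[Mg]Br | intermediate (not isolated)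
14 | (3S,4S)-3-[(E)-5-(tert-butyldimethylsilyloxy)-3-methylpent-3-en-1-yl]-4-(dimethoxymethyl)-4-methyl-1-(trimethylsilyloxy)cyclopent-1-ene (arm trans to CH(OMe)2) | C[Si](C)(C)OC1=C[C@H](CC/C(C)=C/CO[Si](C)(C)C(C)(C)C)[C@@](C)(C(OC)OC)C1 | intermediate
15 | lithium enolate corresponding to 14 | [Li]OC1=C[C@H](CC/C(C)=C/CO[Si](C)(C)C(C)(C)C)[C@@](C)(C(OC)OC)C1 | intermediate (not isolated)
16 | 2-(trifluoroacetyl) ketone (C2 undefined, enolised; other centres as in 14) | O=C1C(C(=O)C(F)(F)F)[C@H](CC/C(C)=C/CO[Si](C)(C)C(C)(C)C)[C@@](C)(C(OC)OC)C1 | intermediate (not isolated)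
17 | (3R,4S)-2-diazo-3-[(E)-5-(tert-butyldimethylsilyloxy)-3-methylpent-3-en-1-yl]-4-(dimethoxymethyl)-4-methylcyclopentan-1-one | O=C1C(=[N+]=[N-])[C@H](CC/C(C)=C/CO[Si](C)(C)C(C)(C)C)[C@@](C)(C(OC)OC)C1 | intermediate
18 | cyclobutylidene ketene (C9=C=O; C1 and C11 as in 17) | O=C=C1C[C@](C)(C(OC)OC)[C@H]1CC/C(C)=C/CO[Si](C)(C)C(C)(C)C | intermediate (not isolated)
19 | methyl (1S,2S,3S)-2-[(E)-5-(tert-butyldimethylsilyloxy)-3-methylpent-3-en-1-yl]-3-(dimethoxymethyl)-3-methylcyclobutane-1-carboxylate (1,2-cis) | COC(=O)[C@H]1C[C@](C)(C(OC)OC)[C@H]1CC/C(C)=C/CO[Si](C)(C)C(C)(C)C | intermediate (not isolated)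
20 | methyl (1R,2S,3S)-2-[(E)-5-(tert-butyldimethylsilyloxy)-3-methylpent-3-en-1-yl]-3-(dimethoxymethyl)-3-methylcyclobutane-1-carboxylate (1,2-trans; CH(OMe)2 trans to the arm) | COC(=O)[C@@H]1C[C@](C)(C(OC)OC)[C@H]1CC/C(C)=C/CO[Si](C)(C)C(C)(C)C | intermediate
21 | methyl 3-[(1R,2S,3S)-2-[(E)-5-(tert-butyldimethylsilyloxy)-3-methylpent-3-en-1-yl]-3-(dimethoxymethyl)-3-methylcyclobutyl]-3-oxopropanoate | COC(=O)CC(=O)[C@@H]1C[C@](C)(C(OC)OC)[C@H]1CC/C(C)=C/CO[Si](C)(C)C(C)(C)C | intermediate
22 | methyl 3-[(1R,2S,3S)-3-(dimethoxymethyl)-2-[(E)-5-hydroxy-3-methylpent-3-en-1-yl]-3-methylcyclobutyl]-3-oxopropanoate | COC(=O)CC(=O)[C@@H]1C[C@](C)(C(OC)OC)[C@H]1CC/C(C)=C/CO | intermediate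
23 | methyl 3-[(1R,2S,3S)-3-(dimethoxymethyl)-2-[(E)-5-(methoxycarbonyloxy)-3-methylpent-3-en-1-yl]-3-methylcyclobutyl]-3-oxopropanoate | COC(=O)OC/C=C(C)/CC[C@H]2[C@H](C(=O)CC(=O)OC)C[C@]2(C)C(OC)OC | intermediate
24 | methyl (1S,4E,9R,11S)-11-(dimethoxymethyl)-4,11-dimethyl-8-oxobicyclo[7.2.0]undec-4-ene-7-carboxylate (C7 epimers and enol) | O=C1C(C(=O)OC)C/C=C(C)/CC[C@H]2[C@H]1C[C@]2(C)C(OC)OC | intermediate
25 | (1S,4E,9R,11S)-11-(dimethoxymethyl)-4,11-dimethylbicyclo[7.2.0]undec-4-en-8-one | O=C1CC/C=C(C)/CC[C@H]2[C@H]1C[C@]2(C)C(OC)OC | intermediate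
26 | (1S,4E,9R,11S)-11-(dimethoxymethyl)-4,11-dimethyl-8-methylenebicyclo[7.2.0]undec-4-ene | C=C1CC/C=C(C)/CC[C@H]2[C@H]1C[C@]2(C)C(OC)OC | intermediate
27 | (1S,4E,9R,11S)-4,11-dimethyl-8-methylenebicyclo[7.2.0]undec-4-ene-11-carbaldehyde | C=C1CC/C=C(C)/CC[C@H]2[C@H]1C[C@]2(C)C=O | intermediate
28 | (S)-(2-methyloxiran-2-yl)methanol ((S)-2-methylglycidol) | C[C@]1(CO)CO1 | starting material
29 | (R)-2-methyloxirane-2-carbaldehyde | C[C@]1(C=O)CO1 | intermediate (not isolated)
30 | (S)-2-ethynyl-2-methyloxirane | C[C@]1(C#C)CO1 | intermediate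
31 | lithium acetylide of 30 | [Li]C#C[C@@]1(C)CO1 | intermediate (not isolated)
32 | 1-[(1S,4E,9R,11S)-4,11-dimethyl-8-methylenebicyclo[7.2.0]undec-4-en-11-yl]-3-[(S)-2-methyloxiran-2-yl]prop-2-yn-1-ol (carbinol epimers) | C=C1CC/C=C(C)/CC[C@H]2[C@H]1C[C@]2(C)C(O)C#C[C@@]3(C)CO3 | intermediate
33 | 1-[(1S,4E,9R,11S)-4,11-dimethyl-8-methylenebicyclo[7.2.0]undec-4-en-11-yl]-3-[(S)-2-methyloxiran-2-yl]prop-2-yn-1-one | C=C1CC/C=C(C)/CC[C@H]2[C@H]1C[C@]2(C)C(=O)C#C[C@@]3(C)CO3 | intermediate
34 | (Z)-1-[(1S,4E,9R,11S)-4,11-dimethyl-8-methylenebicyclo[7.2.0]undec-4-en-11-yl]-3-[(S)-2-methyloxiran-2-yl]prop-2-en-1-one | C=C1CC/C=C(C)/CC[C@H]2[C@H]1C[C@]2(C)C(=O)/C=C\[C@@]3(C)CO3 | intermediate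
35 | hydroperoxy hemiketal of 34 (C1' bearing OH and OOH) | C=C1CC/C=C(C)/CC[C@H]2[C@H]1C[C@]2(C)C(O)(OO)/C=C\[C@@]3(C)CO3 | intermediate (not isolated)
36 | (3R,6R)-3-[(1S,4E,9R,11S)-4,11-dimethyl-8-methylenebicyclo[7.2.0]undec-4-en-11-yl]-6-(hydroxymethyl)-6-methyl-3,6-dihydro-1,2-dioxin-3-ol | C=C1CC/C=C(C)/CC[C@H]2[C@H]1C[C@]2(C)[C@@]1(O)C=C[C@](C)(CO)OO1 | intermediate
37 | [(3R,6R)-6-[(1S,4E,9R,11S)-4,11-dimethyl-8-methylenebicyclo[7.2.0]undec-4-en-11-yl]-6-hydroxy-3-methyl-3,6-dihydro-1,2-dioxin-3-yl]methyl acetate | C=C1CC/C=C(C)/CC[C@H]2[C@H]1C[C@]2(C)[C@@]1(O)C=C[C@](C)(COC(C)=O)OO1 | intermediate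
38 | CNP0169860.1: [(3R,6R)-6-[(1S,4S,5S,9R,11S)-4,5-epoxy-4,11-dimethyl-8-methylenebicyclo[7.2.0]undecan-11-yl]-6-hydroxy-3-methyl-3,6-dihydro-1,2-dioxin-3-yl]methyl acetate | C=C1CC[C@@H]2O[C@@]2(C)CC[C@H]2[C@H]1C[C@]2(C)[C@@]1(O)C=C[C@](C)(COC(C)=O)OO1 | target

**Step count**

Total step count: 24. Longest linear sequence: 20 steps (steps 4–17 and 19–24, from 6 and 7 to 38).

**Steps most likely to fail**

1. Step 22 (Proposed new method). The enone carbonyl oxygen may itself open the epoxide, leading to dihydrofuran-type products. Acid may isomerise the Z-enone before the cascade. The opening may also lose stereospecificity through a tertiary allylic cation. The fallback uses known chemistry and sets out from 34. Catalytic iodine in CH2Cl2 under ambient light isomerises it to the (E)-enone F1, in which carbonyl participation is geometrically impossible. Phosphomolybdic-acid-catalysed perhydrolysis with ethereal H2O2, a reaction known for 2,2-disubstituted epoxides with attack at the more substituted carbon and inversion, then gives the (E)-γ-hydroperoxy enone F2. Irradiation at 350 nm effects the E→Z photoisomerisation known for γ-hydroperoxy enones, and the Z isomer closes spontaneously to the cyclic hemiperketal, so the fallback comes back to the route at 36.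

2. Step 14. π–σ–π isomerisation at the 1,1-disubstituted allyl terminus before ring closure would give the 4Z ring. Attack at C4 would give the seven-membered ring, and intermolecular alkylation would give oligomers. The fallback sets out from 22. Appel bromination (CBr4, PPh3, CH2Cl2, 0 °C) gives the allylic bromide F3. Base-mediated intramolecular SN2 C-alkylation of the β-keto ester (Cs2CO3, MeCN, high dilution) then displaces bromide directly at C6 without any allyl-metal intermediate, so the alkene geometry cannot scramble. It comes back to the route at 24.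

3. Step 21. Over-reduction of the enone, hydrogenation of the strained C4=C5 alkene, Z→E isomerisation on palladium or hydrogenolysis of the vinyl epoxide may erode the Z-enone. The fallback avoids hydrogenation and sets out from 27 and 30. Hydrozirconation of 30 with Cp2Zr(H)Cl, transmetalation to zinc with Me2Zn and addition to 27 give the (E)-allylic alcohol F4. Dess–Martin oxidation gives the (E)-enone F1. This is carried through perhydrolysis to the hydroperoxy enone F2 and photochemical E→Z isomerisation with ring closure, as in the first fallback, and comes back to the route at 36.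

**Further compounds**

F1 | step 22 | (E)-1-[(1S,4E,9R,11S)-4,11-dimethyl-8-methylenebicyclo[7.2.0]undec-4-en-11-yl]-3-[(S)-2-methyloxiran-2-yl]prop-2-en-1-one | C=C1CC/C=C(C)/CC[C@H]2[C@H]1C[C@]2(C)C(=O)/C=C/[C@@]3(C)CO3
F2 | step 22 | (E,4R)-1-[(1S,4E,9R,11S)-4,11-dimethyl-8-methylenebicyclo[7.2.0]undec-4-en-11-yl]-4-hydroperoxy-5-hydroxy-4-methylpent-2-en-1-one | C=C1CC/C=C(C)/CC[C@H]2[C@H]1C[C@]2(C)C(=O)/C=C/[C@](C)(CO)OO
F3 | step 14 | methyl 3-[(1R,2S,3S)-2-[(E)-5-bromo-3-methylpent-3-en-1-yl]-3-(dimethoxymethyl)-3-methylcyclobutyl]-3-oxopropanoate | COC(=O)CC(=O)[C@@H]1C[C@](C)(C(OC)OC)[C@H]1CC/C(C)=C/CBr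
F4 | step 21 | (E)-1-[(1S,4E,9R,11S)-4,11-dimethyl-8-methylenebicyclo[7.2.0]undec-4-en-11-yl]-3-[(S)-2-methyloxiran-2-yl]prop-2-en-1-ol (carbinol epimers) | C=C1CC/C=C(C)/CC[C@H]2[C@H]1C[C@]2(C)C(O)/C=C/[C@@]3(C)CO3
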